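**Retrosynthetic overview** (side-chain locants C1′–C15′ and ring locants C1–C6 as in the name of 27)
1. Last-step disconnection of the C3′(sp3)–C4′(sp2) bond: boron-mediated (Zweifel-type) union of the C17 E-alkenyllithium from iodide 6 with the C14 secondary boronic ester 22, without protecting groups. The enabling feature is the isolated trans C4′=C5′ unit lying between the H/Me-bearing stereocentre C3′ and the hydrogen-free quaternary C6′, so a sec-alkyl group can migrate from boron to C4′ with retention and the skipped diene cannot isomerise.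
2. Left half: quaternary C6′ set by copper–NHC-catalysed SN2′ alkynylation of farnesyl phosphate, then desilylation and hydrozirconation–iodination.
3. Right half: C3′ set by sparteine-controlled lithiation–borylation with MeBpin; ring C1 set trans to the ring C3 methyl by conjugate methylation/allylation of (S)-3,4-dimethylcyclohexenone, whose stereocentre comes from an organocatalytic Michael addition.
4. Ring order: the only ring (the cyclohexane) is closed first, by aldol condensation in step 6; its exocyclic methylene follows by methylenation in step 10.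

Key step: step 14

Assumption: the antipode of the prolinol ether (step 5) is named on the basis of the usual shielding models; if a test reaction shows the opposite sense, the mirror-image catalyst is used and nothing else changes. For the sulfonate imidazolinium ligand (step 2), a test reaction settles the choice of enantiomer.

**Route**

Step 1
Reactants: 1 (2E,6E)-farnesol
Product: 2 diethyl (2E,6E)-3,7,11-trimethyldodeca-2,6,10-trien-1-yl phosphate
Conditions: ClP(O)(OEt)2, Et3N, DMAP (cat.), CH2Cl2, 0 °C
Reagents that add atoms: diethyl chlorophosphate, CCOP(=O)(Cl)OCC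
Why: O-phosphorylation of the primary allylic alcohol under mild base should proceed without allylic transposition and provides the leaving group for allylic substitution.

Step 2
Reactants: 2 diethyl (2E,6E)-3,7,11-trimethyldodeca-2,6,10-trien-1-yl phosphate
Product: 3 [(3S,6E)-3-ethenyl-3,7,11-trimethyldodeca-6,10-dien-1-yn-1-yl]trimethylsilane
Conditions: Me3SiC≡CH, i-Bu2AlH, Et3N (5 mol %), hexanes/THF, 50 °C; then 2, CuCl2·2H2O (5 mol %), trans-1-(2,6-diisopropylphenyl)-4,5-diphenyl-3-(2-sulfonatophenyl)imidazolinium (5.5 mol %, whichever enantiomer leads to the 3S product), THF, −30 °C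
Reagents that add atoms: trimethylsilylacetylene (as its diisobutylalane), C#C[Si](C)(C)C
Why: Copper–NHC-catalysed enantioselective SN2′ allylic substitution with an alkynylalane should deliver the alkynyl group γ-selectively to C3 of the E-trisubstituted allyl phosphate, the chiral sulfonate-bridged copper–NHC complex choosing the alkene face and so setting the quaternary stereocentre (S).

Step 3
Reactants: 3 [(3S,6E)-3-ethenyl-3,7,11-trimethyldodeca-6,10-dien-1-yn-1-yl]trimethylsilane
Product: 4 (3S,6E)-3-ethenyl-3,7,11-trimethyldodeca-6,10-dien-1-yne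
Conditions: K2CO3, MeOH, rt
Reagents that add atoms: none
Why: Base-mediated protodesilylation cleaves only the C(sp)–Si bond and touches none of the alkenes.

Step 4
Reactants: 4 (3S,6E)-3-ethenyl-3,7,11-trimethyldodeca-6,10-dien-1-yne
Product: 6 (1E,3S,6E)-3-ethenyl-1-iodo-3,7,11-trimethyldodeca-1,6,10-triene, via E-alkenylzirconocene chloride 5 (not isolated)
Conditions: Cp2Zr(H)Cl (1.05 equiv), THF, 0 °C → rt; then I2 (1.0 equiv), 0 °C
Reagents that add atoms: iodine, II
Why: Hydrozirconation of the terminal alkyne is syn, places zirconium on the terminal carbon and should outpace reaction at the hindered vinyl group; iodinolysis of the C–Zr bond proceeds with retention to give the E-iodoalkene.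

Step 5
Reactants: 7 propanal; 8 but-3-en-2-one (methyl vinyl ketone)
Product: 9 (2S)-2-methyl-5-oxohexanal
Conditions: (R)-2-[methoxy(diphenyl)methyl]pyrrolidine (5 mol %), ethyl 3,4-dihydroxybenzoate (20 mol %), neat, 4 °C
Reagents that add atoms: none
Why: Enamine-catalysed asymmetric Michael addition, in which the diphenylmethyl group shields one face of the E-enamine so that the enone is attacked from the open face, setting the methyl-bearing stereocentre (S).

Step 6
Reactants: 9 (2S)-2-methyl-5-oxohexanal
Product: 11 (4S)-4-methylcyclohex-2-en-1-one, via ketol 10 (not isolated)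
Conditions: LiOH (cat.), i-PrOH, rt
Reagents that add atoms: none
Why: Intramolecular aldol condensation (6-enolendo-exo-trig closure of the methyl ketone enolate onto the aldehyde) forms the cyclohexenone, and mild hydroxide should cyclise and dehydrate faster than the α-stereocentre epimerises.

Step 7
Reactants: 11 (4S)-4-methylcyclohex-2-en-1-one
Product: 12 {[(3R,4S)-3,4-dimethylcyclohex-1-en-1-yl]oxy}trimethylsilane
Conditions: MeMgBr, CuBr·SMe2 (5 mol %), Me3SiCl, THF, −78 °C; Et3N quench; used crude
Reagents that add atoms: methylmagnesium bromide, C[Mg]Br; chlorotrimethylsilane, C[Si](C)(C)Cl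
Why: Copper-catalysed, silyl-chloride-accelerated conjugate addition traps the enolate regiospecifically as the silyl enol ether; the methyl adds anti to the C4 methyl, a centre that is erased again in step 8.

Step 8
Reactants: 12 {[(3R,4S)-3,4-dimethylcyclohex-1-en-1-yl]oxy}trimethylsilane
Product: 13 (4S)-3,4-dimethylcyclohex-2-en-1-one
Conditions: Pd(OAc)2 (10 mol %), O2 (1 atm), DMSO, rt
Reagents that add atoms: none
Why: Saegusa–Ito oxidation (palladation at C2, β-hydride elimination from C3) regenerates the enone with the new methyl on C3 under neutral conditions that leave the C4 stereocentre untouched.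

Step 9
Reactants: 13 (4S)-3,4-dimethylcyclohex-2-en-1-one
Product: 15 (2R,4S)-3,3,4-trimethyl-2-(prop-2-en-1-yl)cyclohexan-1-one, via lithium enolate 14 (not isolated)
Conditions: Me2CuLi (from CuI, MeLi), Et2O, 0 °C; then allyl bromide, DMPU, THF, −30 °C → rt
Reagents that add atoms: lithium dimethylcuprate, [Li+].C[Cu-]C; allyl bromide, C=CCBr
Why: Cuprate conjugate addition builds the gem-dimethyl carbon and a regiodefined enolate, whose C-allylation occurs axially, anti to the pseudoaxial C3 methyl in the half-chair that keeps the C4 methyl pseudoequatorial, so the allyl group should end trans to the C4 methyl (2R) under substrate control.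

Step 10
Reactants: 15 (2R,4S)-3,3,4-trimethyl-2-(prop-2-en-1-yl)cyclohexan-1-one
Product: 16 (1S,3S)-2,2,3-trimethyl-6-methylidene-1-(prop-2-en-1-yl)cyclohexane
Conditions: Zn, CH2Br2, TiCl4, THF/CH2Cl2, 0 °C → rt
Reagents that add atoms: dibromomethane, BrCBr
Why: Takai–Lombardo methylenation uses a non-basic zinc/titanium gem-dimetallic reagent, which should methylenate the hindered, epimerisable ketone without loss of configuration at the α-carbon.

Step 11
Reactants: 16 (1S,3S)-2,2,3-trimethyl-6-methylidene-1-(prop-2-en-1-yl)cyclohexane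
Product: 18 3-[(1S,3S)-2,2,3-trimethyl-6-methylidenecyclohexyl]propan-1-ol, via trialkylborane 17 (not isolated)
Conditions: Sia2BH (from BH3·SMe2 and 2-methylbut-2-ene, 1.05 equiv), THF, 0 °C; then NaOH, H2O2, 0 °C → rt
Reagents that add atoms: hydrogen peroxide, OO
Why: Anti-Markovnikov hydroboration–oxidation with the bulky dialkylborane should select the monosubstituted allyl terminus over the more hindered 1,1-disubstituted exocyclic alkene.

Step 12
Reactants: 18 3-[(1S,3S)-2,2,3-trimethyl-6-methylidenecyclohexyl]propan-1-ol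
Product: 19 3-[(1S,3S)-2,2,3-trimethyl-6-methylidenecyclohexyl]propyl N,N-di(propan-2-yl)carbamate
Conditions: i-Pr2NC(O)Cl, Et3N, CH2Cl2, reflux
Reagents that add atoms: N,N-diisopropylcarbamoyl chloride, CC(C)N(C(C)C)C(Cl)=O
Why: O-carbamoylation (acyl substitution) installs the group that directs α-lithiation and later serves as the leaving group.

Step 13
Reactants: 19 3-[(1S,3S)-2,2,3-trimethyl-6-methylidenecyclohexyl]propyl N,N-di(propan-2-yl)carbamate
Product: 22 4,4,5,5-tetramethyl-2-{(2S)-4-[(1S,3S)-2,2,3-trimethyl-6-methylidenecyclohexyl]butan-2-yl}-1,3,2-dioxaborolane, via lithiated carbamate 20 (not isolated), via boronate complex 21 (not isolated)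
Conditions: s-BuLi, (−)-sparteine, Et2O, −78 °C; MeBpin, −78 °C; MgBr2·OEt2, then reflux
Reagents that add atoms: 2,4,4,5,5-pentamethyl-1,3,2-dioxaborolane (MeBpin), CB1OC(C)(C)C(C)(C)O1
Why: Lithiation–borylation: sparteine-mediated deprotonation removes the pro-S α-hydrogen, borylation occurs with retention, and the Lewis-acid-promoted 1,2-metallate rearrangement (methyl migration with inversion, carbamate leaving) should give the (S)-secondary boronic ester under reagent control.

Step 14
Reactants: 6 (1E,3S,6E)-3-ethenyl-1-iodo-3,7,11-trimethyldodeca-1,6,10-triene; 22 4,4,5,5-tetramethyl-2-{(2S)-4-[(1S,3S)-2,2,3-trimethyl-6-methylidenecyclohexyl]butan-2-yl}-1,3,2-dioxaborolane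
Product: 27 (1S,3S)-1-[(3S,4E,6S,9E)-6-ethenyl-3,6,10,14-tetramethylpentadeca-4,9,13-trien-1-yl]-2,2,3-trimethyl-6-methylidenecyclohexane, via E-alkenyllithium 23 (not isolated), via alkenyl boronate complex 24 (not isolated), via β-seleno boronic ester 25 (not isolated), via selenoxide 26 (not isolated)
Conditions: 6 (1.1 equiv), t-BuLi (2.2 equiv), THF, −78 °C; 22 (1.0 equiv), −78 °C; PhSeCl (1.1 equiv), THF, −78 °C; then mCPBA (1.05 equiv), −78 → −45 °C
Reagents that add atoms: none
Why: Iodine–lithium exchange on 6 gives the configurationally stable E-alkenyllithium 23, which adds to the boron of 22 to form the tetracoordinate boronate 24; PhSeCl then selenates its electron-rich alkene at C5′ and the secondary alkyl group migrates from boron to C4′ anti to selenium (1,2-metallate rearrangement), forming the C3′–C4′ bond with retention at C3′. Oxidation of 25 at selenium lets the selenoxide oxygen attack boron, and the resulting syn β-elimination of the Se/B pair from the anti adduct can only give the E-alkene, whichever face of 24 was selenated. The closest known reaction type is the Zweifel olefination of secondary boronic esters in its selenium-mediated syn-elimination variant. No ring is closed and no new stereocentre is created: C3′ is carried over intact from 22, C6′ from 6, and the C4′=C5′ geometry follows from the anti-addition/syn-elimination sequence. The selectivity needed is chemoselectivity of PhSeCl and of the peracid for the boronate alkene and for selenium over the four spectator alkenes; it is secured by the far higher nucleophilicity of the ate-complex alkene, by selenide oxidation being much faster than epoxidation at low temperature, and by stoichiometric dosing of both reagents, while the hydrogen-free quaternary C6′ rules out isomerisation of the skipped diene.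

**Compound list**
1 | (2E,6E)-farnesol | OC/C=C(\C)CC/C=C(\C)CCC=C(C)C | starting material
2 | diethyl (2E,6E)-3,7,11-trimethyldodeca-2,6,10-trien-1-yl phosphate | CCOP(=O)(OCC)OC/C=C(\C)CC/C=C(\C)CCC=C(C)C | intermediate
3 | [(3S,6E)-3-ethenyl-3,7,11-trimethyldodeca-6,10-dien-1-yn-1-yl]trimethylsilane | C=C[C@@](C)(C#C[Si](C)(C)C)CC/C=C(\C)CCC=C(C)C | intermediate
4 | (3S,6E)-3-ethenyl-3,7,11-trimethyldodeca-6,10-dien-1-yne | C=C[C@@](C)(C#C)CC/C=C(\C)CCC=C(C)C | intermediate
5 | chlorobis(cyclopentadienyl)[(1E,3S,6E)-3-ethenyl-3,7,11-trimethyldodeca-1,6,10-trien-1-yl]zirconium | C=C[C@@](C)(/C=C/[Zr](Cl)(C1C=CC=C1)C1C=CC=C1)CC/C=C(\C)CCC=C(C)C | intermediate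
6 | (1E,3S,6E)-3-ethenyl-1-iodo-3,7,11-trimethyldodeca-1,6,10-triene | C=C[C@@](C)(/C=C/I)CC/C=C(\C)CCC=C(C)C | intermediate
7 | propanal | CCC=O | starting material
8 | but-3-en-2-one | CC(=O)C=C | starting material
9 | (2S)-2-methyl-5-oxohexanal | C[C@H](C=O)CCC(C)=O | intermediate
10 | (4S)-3-hydroxy-4-methylcyclohexan-1-one (either C3 epimer) | C[C@H]1CCC(=O)CC1O | intermediate
11 | (4S)-4-methylcyclohex-2-en-1-one | C[C@H]1CCC(=O)C=C1 | intermediate
12 | {[(3R,4S)-3,4-dimethylcyclohex-1-en-1-yl]oxy}trimethylsilane | C[C@H]1CCC(O[Si](C)(C)C)=C[C@@H]1C | intermediate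
13 | (4S)-3,4-dimethylcyclohex-2-en-1-one | C[C@H]1CCC(=O)C=C1C | intermediate
14 | lithium (4S)-3,3,4-trimethylcyclohex-1-en-1-olate | C[C@H]1CCC(O[Li])=CC1(C)C | intermediate
15 | (2R,4S)-3,3,4-trimethyl-2-(prop-2-en-1-yl)cyclohexan-1-one | C=CC[C@H]1C(=O)CC[C@H](C)C1(C)C | intermediate
16 | (1S,3S)-2,2,3-trimethyl-6-methylidene-1-(prop-2-en-1-yl)cyclohexane | C=CC[C@H]1C(=C)CC[C@H](C)C1(C)C | intermediate
17 | bis(3-methylbutan-2-yl){3-[(1S,3S)-2,2,3-trimethyl-6-methylidenecyclohexyl]propyl}borane | CC(C)C(C)B(CCC[C@H]1C(=C)CC[C@H](C)C1(C)C)C(C)C(C)C | intermediate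
18 | 3-[(1S,3S)-2,2,3-trimethyl-6-methylidenecyclohexyl]propan-1-ol | OCCC[C@H]1C(=C)CC[C@H](C)C1(C)C | intermediate
19 | 3-[(1S,3S)-2,2,3-trimethyl-6-methylidenecyclohexyl]propyl N,N-di(propan-2-yl)carbamate | CC(C)N(C(C)C)C(=O)OCCC[C@H]1C(=C)CC[C@H](C)C1(C)C | intermediate
20 | (1S)-1-lithio-3-[(1S,3S)-2,2,3-trimethyl-6-methylidenecyclohexyl]propyl N,N-di(propan-2-yl)carbamate (as its (−)-sparteine complex) | [Li][C@H](OC(=O)N(C(C)C)C(C)C)CC[C@H]1C(=C)CC[C@H](C)C1(C)C | intermediate
21 | lithium methyl(pinacolato){(1S)-1-[(diisopropylcarbamoyl)oxy]-3-[(1S,3S)-2,2,3-trimethyl-6-methylidenecyclohexyl]propyl}borate | [Li+].C[B-]1(OC(C)(C)C(C)(C)O1)[C@H](OC(=O)N(C(C)C)C(C)C)CC[C@H]2C(=C)CC[C@H](C)C2(C)C | intermediate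
22 | 4,4,5,5-tetramethyl-2-{(2S)-4-[(1S,3S)-2,2,3-trimethyl-6-methylidenecyclohexyl]butan-2-yl}-1,3,2-dioxaborolane | C[C@H](B1OC(C)(C)C(C)(C)O1)CC[C@H]2C(=C)CC[C@H](C)C2(C)C | intermediate
23 | [(1E,3S,6E)-3-ethenyl-3,7,11-trimethyldodeca-1,6,10-trien-1-yl]lithium | C=C[C@@](C)(/C=C/[Li])CC/C=C(\C)CCC=C(C)C | intermediate
24 | lithium (E)-alkenyl(sec-alkyl)pinacolatoborate from 23 and 22 | [Li+].C=C[C@@](C)(/C=C/[B-]1(OC(C)(C)C(C)(C)O1)[C@@H](C)CC[C@H]2C(=C)CC[C@H](C)C2(C)C)CC/C=C(\C)CCC=C(C)C | intermediate
25 | β-(phenylselanyl) boronic ester: C4′ carries Bpin, C5′ carries SePh (one of the two anti adducts drawn; the other has both new centres inverted) | C=C[C@@](C)([C@H]([Se]c1ccccc1)[C@@H](B2OC(C)(C)C(C)(C)O2)[C@@H](C)CC[C@H]3C(=C)CC[C@H](C)C3(C)C)CC/C=C(\C)CCC=C(C)C | intermediate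
26 | selenoxide of 25 | C=C[C@@](C)([C@H]([Se](=O)c1ccccc1)[C@@H](B2OC(C)(C)C(C)(C)O2)[C@@H](C)CC[C@H]3C(=C)CC[C@H](C)C3(C)C)CC/C=C(\C)CCC=C(C)C | intermediate
27 | (1S,3S)-1-[(3S,4E,6S,9E)-6-ethenyl-3,6,10,14-tetramethylpentadeca-4,9,13-trien-1-yl]-2,2,3-trimethyl-6-methylidenecyclohexane (CNP0322301.1) | C=C[C@@](C)(/C=C/[C@@H](C)CC[C@H]1C(=C)CC[C@H](C)C1(C)C)CC/C=C(\C)CCC=C(C)C | target

**Step count and risks**
Total steps: 14 (left half steps 1–4, right half steps 5–13, union step 14). Longest linear sequence: 10 (steps 5–14).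

Steps most likely to fail:

1. Step 14. The electrophilic selenium reagent or the peracid may attack the spectator trisubstituted alkenes, ate-complex formation and migration may be slow next to the quaternary carbon, or premature anti-elimination may leak Z-alkene. The fallback sets out from 4 (and uses 22) and comes back at 27. Alkyne 4 would be lithiated (n-BuLi, THF, −78 °C) and iodinated (I2) to (3S,6E)-3-ethenyl-1-iodo-3,7,11-trimethyldodeca-6,10-dien-1-yne F1. Syn-hydroboration with dicyclohexylborane (1.0 equiv, THF, 0 °C) would give the (Z)-α-iodoalkenyl(dicyclohexyl)borane F2, and protonolysis with AcOH the (1Z,3S,6E)-3-ethenyl-1-iodo-3,7,11-trimethyldodeca-1,6,10-triene F3. t-BuLi (THF, −78 °C) would convert it into the Z-alkenyllithium F4, which with 22 forms the Z-alkenyl boronate complex F5. I2 in THF/MeOH at −78 °C would give the β-iodo boronic ester F6, and NaOMe would induce anti-elimination to 27. This is the classical iodine/methoxide Zweifel olefination, which inverts the alkene geometry (Z to E) and keeps both the selenium electrophile and the peracid out of the flask.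

2. Step 9. C-allylation of the hindered, copper-associated enolate next to the new quaternary carbon may be slow, with O-allylation, proton exchange and erosion of the trans facial selectivity. The fallback sets out from 13 and comes back at 15. Enolate 14, generated as before, would be O-acylated with allyl chloroformate to allyl (4S)-3,3,4-trimethylcyclohex-1-en-1-yl carbonate F7. Pd(PPh3)4 (cat., THF, rt) would then effect decarboxylative Tsuji allylation to 15. C–C bond formation then occurs within a neutral π-allylpalladium/enolate ion pair, regiospecifically at C2 and from the face anti to the axial C3 methyl, without strongly basic conditions that could epimerise C2.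

3. Step 2. Facial discrimination by the copper–NHC catalyst may be insufficient, or α-substitution (SN2) may compete, with the silyl-substituted alkynylalane. The fallback sets out from 1 and comes back at 3. Sharpless asymmetric epoxidation of 1 (Ti(OiPr)4, D-(−)-diethyl tartrate, t-BuOOH, 4 Å molecular sieves, CH2Cl2, −20 °C) would give (2R,3R)-2,3-epoxyfarnesol F8. Opening at the tertiary C3 with inversion by Et2AlC≡CSiMe3 (from LiC≡CSiMe3 and Et2AlCl, toluene, 0 °C) would give the (2S,3R)-1,2-diol F9. NaIO4 (THF/H2O) would cleave it to (2R,5E)-2,6,10-trimethyl-2-[(trimethylsilyl)ethynyl]undeca-5,9-dienal F10, and Wittig methylenation (Ph3PCH3Br, KN(SiMe3)2, THF) would return 3. The quaternary centre then derives from a reagent-controlled epoxidation and a stereospecific substitution instead of catalytic allylic substitution.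

**Further compounds**
F1 | step 14 | (3S,6E)-3-ethenyl-1-iodo-3,7,11-trimethyldodeca-6,10-dien-1-yne | C=C[C@@](C)(C#CI)CC/C=C(\C)CCC=C(C)C
F2 | step 14 | dicyclohexyl[(1Z,3S,6E)-3-ethenyl-1-iodo-3,7,11-trimethyldodeca-1,6,10-trien-1-yl]borane | C=C[C@@](C)(/C=C(\I)B(C1CCCCC1)C1CCCCC1)CC/C=C(\C)CCC=C(C)C
F3 | step 14 | (1Z,3S,6E)-3-ethenyl-1-iodo-3,7,11-trimethyldodeca-1,6,10-triene | C=C[C@@](C)(/C=C\I)CC/C=C(\C)CCC=C(C)C
F4 | step 14 | [(1Z,3S,6E)-3-ethenyl-3,7,11-trimethyldodeca-1,6,10-trien-1-yl]lithium | C=C[C@@](C)(/C=C\[Li])CC/C=C(\C)CCC=C(C)C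
F5 | step 14 | lithium (Z)-alkenyl(sec-alkyl)pinacolatoborate from F4 and 22 | [Li+].C=C[C@@](C)(/C=C\[B-]1(OC(C)(C)C(C)(C)O1)[C@@H](C)CC[C@H]2C(=C)CC[C@H](C)C2(C)C)CC/C=C(\C)CCC=C(C)C
F6 | step 14 | β-iodo boronic ester: C4′ carries Bpin, C5′ carries iodine (one of the two anti adducts) | C=C[C@@](C)([C@@H](I)[C@@H](B2OC(C)(C)C(C)(C)O2)[C@@H](C)CC[C@H]3C(=C)CC[C@H](C)C3(C)C)CC/C=C(\C)CCC=C(C)C
F7 | step 9 | allyl (4S)-3,3,4-trimethylcyclohex-1-en-1-yl carbonate | C[C@H]1CCC(OC(=O)OCC=C)=CC1(C)C
F8 | step 2 | (2R,3R)-2,3-epoxyfarnesol | OC[C@H]1O[C@]1(C)CC/C=C(\C)CCC=C(C)C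
F9 | step 2 | (2S,3R,6E)-3,7,11-trimethyl-3-[(trimethylsilyl)ethynyl]dodeca-6,10-diene-1,2-diol | OC[C@@H](O)[C@@](C)(C#C[Si](C)(C)C)CC/C=C(\C)CCC=C(C)C
F10 | step 2 | (2R,5E)-2,6,10-trimethyl-2-[(trimethylsilyl)ethynyl]undeca-5,9-dienal | O=C[C@@](C)(C#C[Si](C)(C)C)CC/C=C(\C)CCC=C(C)C
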